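## Retrosynthetic overview

1. Target ⇐ final C6–O desilylation; C15 aldehyde from allylic oxidation of a C5 isopropenyl group; C9 methacrylate by acylation; C11=C13 by Eschenmoser methylenation.
2. Oxirane (ring 3, formed last) ⇐ chlorohydrin closure; 9α-OH ⇐ C1-hydroxyl-directed anti reduction of a C9 ketone.
3. cis-γ-Lactone (ring 2) ⇐ Mukaiyama–Michael addition of an acetic acid ketene acetal to a C7=C8 enone, C8 bromination, intramolecular carboxylate SN2 at C8.
4. Enone ⇐ Saegusa oxidation; 6β-OH ⇐ bulky-hydride reduction of the C6 ketone (unmasked from a ketal) cis to the isopropenyl group.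
5. Key disconnection: C5–C4 and C10–C1 (stereocentres C5, C10, C1) by a new copper-catalysed enantioselective conjugate isopropenylation / chloroacetaldehyde aldol on an enone ketal; the carbocycle (ring 1) is bought.

Assumption: 1, 4 and 5 are bought (5 dried and distilled as the monomer); ring carbons carry elemanolide numbers (C5–C10 ring, C1/C2 oxirane, C11–C13 lactone, C14 methyl, C15 aldehyde), β is the face of the C10 methyl and α the opposite face; the ligand enantiomer in step 3 is chosen to deliver isopropenyl to the β face of C5 (the sense is checked in the first run).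

## Route

Step 1
Reactants: 1 enone ketal (1,4-dioxaspiro[4.5]dec-6-en-8-one)
Product: 2 iodo enone ketal (7-iodo-1,4-dioxaspiro[4.5]dec-6-en-8-one)
Conditions: I2, pyridine, CH2Cl2, 0 °C to rt
Reagents that add atoms: iodine, II
Why: Pyridine-mediated α-iodination of an enone (conjugate addition of pyridine, iodination of the enolate, E1cB loss of pyridinium) is the standard route to 2-iodoenones and leaves the ketal intact.

Step 2
Reactants: 2 iodo enone ketal
Product: 3 methyl enone ketal (7-methyl-1,4-dioxaspiro[4.5]dec-6-en-8-one; ketone carbon = C9, methyl-bearing carbon = C10, β-carbon = C5, ketal carbon = C6)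
Conditions: MeB(OH)2, PdCl2(dppf) (5 mol %), Cs2CO3, dioxane/H2O, 80 °C
Reagents that add atoms: methylboronic acid, CB(O)O
Why: Suzuki–Miyaura cross-coupling of the 2-iodoenone installs the C14 methyl on the future C10 under basic conditions that the ketal tolerates.

Step 3
Reactants: 3 methyl enone ketal; 4 2-bromopropene; 5 chloroacetaldehyde
Product: 9 aldol chlorohydrin (6,6-ethylenedioxy-5β-isopropenyl-10β-methyl-10α-[(1S)-2-chloro-1-hydroxyethyl]cyclohexan-9-one), via isopropenyllithium 6 (not isolated), via dimethyl(isopropenyl)aluminium 7 (not isolated), via dimethylaluminium enolate 8 (not isolated)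
Conditions: 4, t-BuLi (2 equiv), Et2O, −78 °C; Me2AlCl, −78 to −30 °C; 3, Cu(OTf)2 (5 mol %), C2-symmetric N,N-bis[1-(2-naphthyl)ethyl]-P,P-diphenylphosphinous amide (10 mol %, whichever enantiomer gives the S enolate 8), Et2O, −30 °C; 5, −78 °C; aq. NH4Cl
Reagents that add atoms: none
Why: Proposed new method: a monovalent copper–aminophosphine catalyst (formed from Cu(OTf)2 and the alane) transfers the isopropenyl group of 7 enantioselectively to C5 of the hindered α-methyl γ-ketal enone (π-complex, trivalent copper β-adduct, reductive elimination), and the regiodefined aluminium enolate 8 is trapped by chloroacetaldehyde anti to the new C5 substituent through a closed Zimmerman–Traxler chair with CH2Cl equatorial, which sets C10 (methyl β) and the (S)-carbinol C1 in the same flask; the closest known reactions are copper-catalysed asymmetric conjugate additions of alkenylalanes to cyclic enones and tandem conjugate addition–aldol reactions of zinc or aluminium enolates, neither shown for an α-substituted γ,γ-dialkoxy enone or with an α-chloro aldehyde.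

Step 4
Reactants: 9 aldol chlorohydrin
Product: 10 hydroxy diketone (5β-isopropenyl-10β-methyl-10α-[(1S)-2-chloro-1-hydroxyethyl]cyclohexane-6,9-dione)
Conditions: 2 M HCl, THF, rt
Reagents that add atoms: water, O
Why: Acid-catalysed ketal hydrolysis unveils the C6 ketone; the quaternary C10 prevents dehydration of the β-hydroxy ketone and mild acid at rt does not conjugate the isopulegone-type β,γ-enone.

Step 5
Reactants: 10 hydroxy diketone
Product: 11 silyloxy diketone (5β-isopropenyl-10β-methyl-10α-[(1S)-2-chloro-1-(triethylsilyloxy)ethyl]cyclohexane-6,9-dione)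
Conditions: Et3SiOTf, 2,6-lutidine, CH2Cl2, −78 °C
Reagents that add atoms: triethylsilyl trifluoromethanesulfonate, CC[Si](CC)(CC)OS(=O)(=O)C(F)(F)F
Why: Silyl ether protection of the hindered C1 carbinol blocks retro-aldol and premature epoxide closure and can later be removed in the presence of a tert-butyldimethylsilyl ether.

Step 6
Reactants: 11 silyloxy diketone
Product: 12 hydroxy ketone (6β-hydroxy-5β-isopropenyl-10β-methyl-10α-[(1S)-2-chloro-1-(triethylsilyloxy)ethyl]cyclohexan-9-one)
Conditions: LiBH(s-Bu)3 (1.05 equiv), THF, −78 °C; H2O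
Reagents that add atoms: none
Why: In this diastereoselective ketone reduction the bulky borohydride attacks the less hindered C6 ketone (C9 is shielded by the quaternary C10) from the equatorial α face anti to the adjacent isopropenyl group, as in the isopulegone to neoisopulegol reduction, giving the axial 6β-alcohol cis to the C5 substituent.

Step 7
Reactants: 12 hydroxy ketone
Product: 13 bis-silyl ketone (6β-(tert-butyldimethylsilyloxy)-5β-isopropenyl-10β-methyl-10α-[(1S)-2-chloro-1-(triethylsilyloxy)ethyl]cyclohexan-9-one)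
Conditions: t-BuMe2SiOTf, 2,6-lutidine, CH2Cl2, 0 °C
Reagents that add atoms: tert-butyldimethylsilyl trifluoromethanesulfonate, CC(C)(C)[Si](C)(C)OS(=O)(=O)C(F)(F)F
Why: Silyl triflate protection of the axial C6 hydroxyl gives a robust ether that later directs the C7 addition and stays on until the last step.

Step 8
Reactants: 13 bis-silyl ketone
Product: 15 enone (6β-(tert-butyldimethylsilyloxy)-5β-isopropenyl-10β-methyl-10α-[(1S)-2-chloro-1-(triethylsilyloxy)ethyl]cyclohex-7-en-9-one), via trimethylsilyl enol ether 14 (not isolated)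
Conditions: LiN(i-Pr)2, Me3SiCl, THF, −78 °C; Pd(OAc)2 (1.1 equiv), MeCN, rt
Reagents that add atoms: none
Why: Saegusa–Ito oxidation is regiospecific here because the C9 ketone can enolise only toward C8 (C10 is quaternary), so 14 and hence the C7=C8 enone form as single regioisomers.

Step 9
Reactants: 15 enone
Product: 19 keto lactone (9-oxo-8α,12-olide cis-fused at C7/C8 with 6β-(tert-butyldimethylsilyloxy), 5β-isopropenyl, 10β-methyl, 10α-[(1S)-2-chloro-1-(triethylsilyloxy)ethyl]), via bis-silyl Michael adduct 16 (not isolated), via bromo keto silyl ester 17 (not isolated), via sodium carboxylate 18 (not isolated)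
Conditions: CH2=C(OSiMe3)2, Me3SiOTf (5 mol %), CH2Cl2, −78 °C; NBS, THF, −78 to 0 °C; aq. NaHCO3, rt
Reagents that add atoms: ketene bis(trimethylsilyl) acetal, C=C(O[Si](C)(C)C)O[Si](C)(C)C
Why: The Mukaiyama–Michael addition occurs at C7 anti to the 6β-silyloxy and 5β-isopropenyl groups (side chain α), NBS brominates the resulting silyl enol ether at C8 anti to that chain, and the liberated carboxylate displaces the α-keto bromide intramolecularly (SN2 with inversion), which can only give the cis-fused lactone with the C8 oxygen α.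

Step 10
Reactants: 19 keto lactone
Product: 20 hydroxy keto lactone (as 19 with a free (1S)-hydroxyl at C1)
Conditions: HF·pyridine, pyridine, THF, 0 °C
Reagents that add atoms: none
Why: Buffered fluoride desilylation cleaves the triethylsilyl ether selectively over the hindered secondary tert-butyldimethylsilyl ether.

Step 11
Reactants: 20 hydroxy keto lactone
Product: 21 anti diol lactone (9α-hydroxy-8α,12-olide with 10α-[(1S)-2-chloro-1-hydroxyethyl])
Conditions: Me4NBH(OAc)3, MeCN/AcOH (1:1), −35 °C
Reagents that add atoms: none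
Why: In this Evans–Saksena reduction the C1 hydroxyl binds the acetoxyborohydride and delivers hydride intramolecularly through a chair transition state (C1 chain equatorial), giving the 1,3-anti diol, that is the 9α-alcohol, which is also the face favoured by attack anti to the lactone ring.

Step 12
Reactants: 21 anti diol lactone
Product: 22 epoxy alcohol lactone (9α-hydroxy-8α,12-olide with 10α-[(S)-oxiranyl])
Conditions: K2CO3, MeOH, 0 °C
Reagents that add atoms: none
Why: Williamson-type 3-exo-tet closure of the chlorohydrin by the C1 alkoxide gives the oxirane with retention at C1 (the C1–O bond is not broken) and is much faster than oxetane formation from the C9 hydroxyl.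

Step 13
Reactants: 22 epoxy alcohol lactone
Product: 25 methylene lactone alcohol (9α-hydroxy-11(13)-en-8α,12-olide), via Mannich base 23 (not isolated), via trimethylammonium iodide 24 (not isolated)
Conditions: LiN(i-Pr)2 (2.5 equiv), THF, −78 °C; (CH2=NMe2)I, −78 °C to rt; MeI, MeOH, rt; aq. NaHCO3/CH2Cl2, rt
Reagents that add atoms: N,N-dimethylmethyleneiminium iodide, C=[N+](C)C.[I-]
Why: In this Eschenmoser α-methylenation the lactone enolate (C9 alkoxide as spectator) is aminomethylated (Mannich reaction), and quaternisation followed by E1cB elimination gives the exocyclic methylene without touching the oxirane.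

Step 14
Reactants: 25 methylene lactone alcohol
Product: 26 methacrylate (9α-methacryloyloxy-11(13)-en-8α,12-olide)
Conditions: methacrylic anhydride, Et3N, DMAP, CH2Cl2, rt
Reagents that add atoms: methacrylic anhydride, C=C(C)C(=O)OC(=O)C(C)=C
Why: DMAP-catalysed acylation of the only free hydroxyl gives the C9 ester with retention of configuration.

Step 15
Reactants: 26 methacrylate
Product: 28 silyl-protected enal (6β-(tert-butyldimethylsilyloxy)-15-oxo compound), via allylic alcohol 27 (not isolated)
Conditions: SeO2 (0.5 equiv), t-BuOOH, CH2Cl2, rt; MnO2, CH2Cl2, rt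
Reagents that add atoms: tert-butyl hydroperoxide, CC(C)(C)OO; selenium dioxide (oxygen carrier), O=[Se]=O
Why: Riley allylic oxidation (ene reaction then 2,3-sigmatropic shift) attacks only the electron-rich isopropenyl group at its methyl (preferred over the hindered C5 methine; the acrylate-type alkenes are inert), and MnO2 takes 27 on to the enal while C6–O is still silylated, so no lactol or second lactone can form.

Step 16
Reactants: 28 silyl-protected enal
Product: 29 target CNP0124638.3
Conditions: HF·pyridine, pyridine, THF, 0 °C to rt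
Reagents that add atoms: none
Why: Buffered HF·pyridine desilylation frees the 6β-hydroxyl under conditions that terminal epoxides, enals, α-methylene lactones and acrylates tolerate.

## Compound list

1 | 1,4-dioxaspiro[4.5]dec-6-en-8-one | O=C1C=CC2(CC1)OCCO2 | starting material
2 | 7-iodo-1,4-dioxaspiro[4.5]dec-6-en-8-one | O=C1CCC2(OCCO2)C=C1I | intermediate
3 | 7-methyl-1,4-dioxaspiro[4.5]dec-6-en-8-one | CC1=CC2(CCC1=O)OCCO2 | intermediate
4 | 2-bromopropene | CC(Br)=C | starting material
5 | chloroacetaldehyde | ClCC=O | starting material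
6 | isopropenyllithium (not isolated) | [Li]C(C)=C | intermediate
7 | dimethyl(isopropenyl)aluminium (not isolated) | C[Al](C)C(C)=C | intermediate
8 | dimethylaluminium enolate of the 5β-isopropenyl-10-methyl-6,6-ethylenedioxy C9 ketone (not isolated) | CC1=C(O[Al](C)C)CCC2(OCCO2)[C@H]1C(C)=C | intermediate
9 | 6,6-ethylenedioxy-5β-isopropenyl-10β-methyl-10α-[(1S)-2-chloro-1-hydroxyethyl]cyclohexan-9-one | O=C1CCC2(OCCO2)[C@@H](C(C)=C)[C@]1(C)[C@H](O)CCl | intermediate
10 | 5β-isopropenyl-10β-methyl-10α-[(1S)-2-chloro-1-hydroxyethyl]cyclohexane-6,9-dione | O=C1CCC(=O)[C@@H](C(C)=C)[C@]1(C)[C@H](O)CCl | intermediate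
11 | 5β-isopropenyl-10β-methyl-10α-[(1S)-2-chloro-1-(triethylsilyloxy)ethyl]cyclohexane-6,9-dione | O=C1CCC(=O)[C@@H](C(C)=C)[C@]1(C)[C@H](O[Si](CC)(CC)CC)CCl | intermediate
12 | 6β-hydroxy-5β-isopropenyl-10β-methyl-10α-[(1S)-2-chloro-1-(triethylsilyloxy)ethyl]cyclohexan-9-one | O=C1CC[C@@H](O)[C@@H](C(C)=C)[C@]1(C)[C@H](O[Si](CC)(CC)CC)CCl | intermediate
13 | 6β-(tert-butyldimethylsilyloxy)-5β-isopropenyl-10β-methyl-10α-[(1S)-2-chloro-1-(triethylsilyloxy)ethyl]cyclohexan-9-one | O=C1CC[C@@H](O[Si](C)(C)C(C)(C)C)[C@@H](C(C)=C)[C@]1(C)[C@H](O[Si](CC)(CC)CC)CCl | intermediate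
14 | C9 trimethylsilyl enol ether (C8=C9) of 13 (not isolated) | C[Si](C)(C)OC1=CC[C@@H](O[Si](C)(C)C(C)(C)C)[C@@H](C(C)=C)[C@]1(C)[C@H](O[Si](CC)(CC)CC)CCl | intermediate
15 | 6β-(tert-butyldimethylsilyloxy)-5β-isopropenyl-10β-methyl-10α-[(1S)-2-chloro-1-(triethylsilyloxy)ethyl]cyclohex-7-en-9-one | O=C1C=C[C@@H](O[Si](C)(C)C(C)(C)C)[C@@H](C(C)=C)[C@]1(C)[C@H](O[Si](CC)(CC)CC)CCl | intermediate
16 | Michael adduct: C9 trimethylsilyl enol ether carrying 7α-CH2CO2SiMe3 (not isolated) | C[Si](C)(C)OC1=C[C@H](CC(=O)O[Si](C)(C)C)[C@@H](O[Si](C)(C)C(C)(C)C)[C@@H](C(C)=C)[C@]1(C)[C@H](O[Si](CC)(CC)CC)CCl | intermediate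
17 | 8β-bromo C9 ketone carrying 7α-CH2CO2SiMe3 (not isolated) | O=C1[C@@H](Br)[C@H](CC(=O)O[Si](C)(C)C)[C@@H](O[Si](C)(C)C(C)(C)C)[C@@H](C(C)=C)[C@]1(C)[C@H](O[Si](CC)(CC)CC)CCl | intermediate
18 | sodium carboxylate of the 8β-bromo keto acid (not isolated) | O=C1[C@@H](Br)[C@H](CC(=O)[O-])[C@@H](O[Si](C)(C)C(C)(C)C)[C@@H](C(C)=C)[C@]1(C)[C@H](O[Si](CC)(CC)CC)CCl.[Na+] | intermediate
19 | cis-fused 9-oxo-8α,12-olide with 6β-OTBS, 5β-isopropenyl, 10β-methyl, 10α-[(1S)-2-chloro-1-(triethylsilyloxy)ethyl] | O=C1[C@@H]2OC(=O)C[C@@H]2[C@@H](O[Si](C)(C)C(C)(C)C)[C@@H](C(C)=C)[C@]1(C)[C@H](O[Si](CC)(CC)CC)CCl | intermediate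
20 | as 19 with free (1S)-hydroxyl at C1 | O=C1[C@@H]2OC(=O)C[C@@H]2[C@@H](O[Si](C)(C)C(C)(C)C)[C@@H](C(C)=C)[C@]1(C)[C@H](O)CCl | intermediate
21 | 9α-hydroxy-8α,12-olide with 10α-[(1S)-2-chloro-1-hydroxyethyl] (1,3-anti diol) | O[C@@H]1[C@@H]2OC(=O)C[C@@H]2[C@@H](O[Si](C)(C)C(C)(C)C)[C@@H](C(C)=C)[C@]1(C)[C@H](O)CCl | intermediate
22 | 9α-hydroxy-8α,12-olide with 10α-[(S)-oxiranyl] | O[C@@H]1[C@@H]2OC(=O)C[C@@H]2[C@@H](O[Si](C)(C)C(C)(C)C)[C@@H](C(C)=C)[C@]1(C)[C@H]1CO1 | intermediate
23 | 11-(dimethylaminomethyl) lactone, C11 epimers (not isolated) | O[C@@H]1[C@@H]2OC(=O)C(CN(C)C)[C@@H]2[C@@H](O[Si](C)(C)C(C)(C)C)[C@@H](C(C)=C)[C@]1(C)[C@H]1CO1 | intermediate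
24 | 11-(trimethylammoniomethyl) lactone iodide (not isolated) | O[C@@H]1[C@@H]2OC(=O)C(C[N+](C)(C)C)[C@@H]2[C@@H](O[Si](C)(C)C(C)(C)C)[C@@H](C(C)=C)[C@]1(C)[C@H]1CO1.[I-] | intermediate
25 | 9α-hydroxy-11(13)-en-8α,12-olide with 6β-OTBS, 5β-isopropenyl, 10α-[(S)-oxiranyl] | O[C@@H]1[C@@H]2OC(=O)C(=C)[C@@H]2[C@@H](O[Si](C)(C)C(C)(C)C)[C@@H](C(C)=C)[C@]1(C)[C@H]1CO1 | intermediate
26 | 9α-methacrylate of 25 | C=C(C)C(=O)O[C@@H]1[C@@H]2OC(=O)C(=C)[C@@H]2[C@@H](O[Si](C)(C)C(C)(C)C)[C@@H](C(C)=C)[C@]1(C)[C@H]1CO1 | intermediate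
27 | 15-hydroxy compound, C5 substituent 3-hydroxyprop-1-en-2-yl (not isolated) | C=C(C)C(=O)O[C@@H]1[C@@H]2OC(=O)C(=C)[C@@H]2[C@@H](O[Si](C)(C)C(C)(C)C)[C@@H](C(=C)CO)[C@]1(C)[C@H]1CO1 | intermediate
28 | 6-O-TBS ether of the target (15-al) | C=C(C)C(=O)O[C@@H]1[C@@H]2OC(=O)C(=C)[C@@H]2[C@@H](O[Si](C)(C)C(C)(C)C)[C@@H](C(=C)C=O)[C@]1(C)[C@H]1CO1 | intermediate
29 | CNP0124638.3: 6β-hydroxy, 5β-(3-oxoprop-1-en-2-yl), 10β-methyl, 10α-[(S)-oxiranyl], 9α-methacryloyloxy, 11(13)-en-8α,12-olide | C=C(C)C(=O)O[C@@H]1[C@@H]2OC(=O)C(=C)[C@@H]2[C@@H](O)[C@@H](C(=C)C=O)[C@]1(C)[C@H]1CO1 | target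

## Step count and risks

Total: 16 steps. Longest linear sequence: 16 steps (1 to 29); 4 and 5 are bought.

Most likely to fail:

**Step 3 (the proposed new step).** The β-carbon of 3 is flanked by the ketal and the enone is α-substituted, so catalytic turnover, ee and the aldol diastereoselectivity are all unproven. Fallback with known chemistry, from 3 back to 9: CH2=C(CH3)MgBr with CuBr·SMe2 (5 mol %) and Me3SiCl in THF at −78 °C gives the racemic trimethylsilyl enol ether F1. MeLi regenerates the lithium enolate, which undergoes the same chair-controlled aldol with 5 to give the racemate, that is 9 together with its mirror image ent-9 F2. Preparative chiral SFC separates 9, which re-enters at step 4.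

**Step 9.** The C8 bromination and carboxylate displacement may be slow or give side products on this crowded ketone. Fallback from 15 back to 19: the Mukaiyama–Michael adduct 16 is made as before but oxidised rather than brominated. Rubottom oxidation with dimethyldioxirane (1 equiv, acetone/CH2Cl2, −78 °C) and a mild acidic work-up give the 8β-hydroxy keto acid F3 (hydroxyl trans to the side chain). Mitsunobu lactonisation (PPh3, DIAD, THF, 0 °C) then closes the ring with inversion at C8 to give 19.

**Step 15.** Riley oxidation may be low-yielding or unselective on this polyfunctional substrate. Fallback from 26 back to 28: ene-type allylic chlorination of the isopropenyl group with Ca(OCl)2 and solid CO2 in CH2Cl2/H2O at 0 °C gives the 2-(chloromethyl)allyl compound F4. Oxidation of the allylic chloride with N-methylmorpholine N-oxide in MeCN gives the enal 28.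

## Further compounds

F1 | step 3 | racemic 6-isopropenyl-7-methyl-8-(trimethylsilyloxy)-1,4-dioxaspiro[4.5]dec-7-ene | CC1=C(O[Si](C)(C)C)CCC2(OCCO2)C1C(C)=C
F2 | step 3 | ent-9 (mirror image of the aldol chlorohydrin) | O=C1CCC2(OCCO2)[C@H](C(C)=C)[C@@]1(C)[C@@H](O)CCl
F3 | step 9 | 8β-hydroxy-9-oxo 7α-acetic acid (6β-OTBS, 5β-isopropenyl, 10β-methyl, 10α-[(1S)-2-chloro-1-(triethylsilyloxy)ethyl]) | O=C1[C@@H](O)[C@H](CC(=O)O)[C@@H](O[Si](C)(C)C(C)(C)C)[C@@H](C(C)=C)[C@]1(C)[C@H](O[Si](CC)(CC)CC)CCl
F4 | step 15 | allylic chloride, C5 substituent 3-chloroprop-1-en-2-yl | C=C(C)C(=O)O[C@@H]1[C@@H]2OC(=O)C(=C)[C@@H]2[C@@H](O[Si](C)(C)C(C)(C)C)[C@@H](C(=C)CCl)[C@]1(C)[C@H]1CO1
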